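**Plan**

- Retrosynthesis: after the three benzyl ethers are removed, the butane-1,4-diol is cut at its two C–CH2Ar bonds, Cα–CH2 (ring A, the chain guaiacyl ring) and Cβ–CH2 (C5 of the benzofuran, ring B). The dihydrofuran ring is cut at O1–C2 and at C2–C3.
- Enabling feature: HOCH2–CαH(CH2Ar)–CβH(CH2Ar')–CH2OH has two adjacent CH stereocentres, each bearing a hydroxymethyl and an arylmethyl group. It is the reduced form of a trans-3,4-disubstituted γ-butyrolactone whose carbonyl carbon and acetal carbon are the two CH2OH carbons.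
- Forward order: the dihydrofuran ring is made first (aldol for C2–C3, acid closure for O1–C2). Its C5 bromide is then turned into a 1,3-dithiane, and the chain is joined in one pot on a five-membered menthyloxybutenolide template. Desulfurisation, reductive opening of the lactone acetal and debenzylation follow.
- Stereochemistry: benzofuran C3 comes from an Evans oxazolidinone aldol and C2 from thermodynamically controlled trans ring closure. Cβ and then Cα are relayed from the (5R) acetal carbon of the butenolide, which is secured by crystallisation against l-menthol.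

Key step: step 15

Assumption: 4-benzyloxy-3-methoxybenzyl alcohol and 4-benzyloxy-3-methoxybenzaldehyde are both bought; the hemiacetal from furfural is racemic and configurationally labile, so chirality enters only at the menthyl acetal. Ring C is the 2-aryl group of the benzofuran.

**Route**

Step 1
Reactants: 1 furfural
Product: 3 5-hydroxyfuran-2(5H)-one (racemic), via furfural endoperoxide 2 (not isolated)
Conditions: O2, hν (visible lamp), rose bengal disodium salt C20H2Cl4I4Na2O5 (cat.), MeOH, rt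
Reagents that add atoms: dioxygen O=O
Why: Dye-sensitised singlet-oxygen [4+2] cycloaddition to the furan gives the endoperoxide, which methanol fragments with loss of the formyl carbon as methyl formate (furan photooxygenation); no stereocentre is controlled.

Step 2
Reactants: 3 5-hydroxyfuran-2(5H)-one; 4 l-menthol
Product: 5 (5R)-5-[(1R,2S,5R)-menthyloxy]furan-2(5H)-one
Conditions: (1S)-10-camphorsulfonic acid (cat.), toluene, reflux (Dean–Stark); crystallisation from petroleum ether, −20 °C; mother liquor re-equilibrated with acid and recrystallised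
Reagents that add atoms: none
Why: Acid-catalysed acetalisation of the hemiacetal gives both C5 epimers, which interconvert under acid, and the (5R) epimer should crystallise, so C5 is set by crystallisation-driven diastereomer selection against l-menthol.

Step 3
Reactants: 6 4-benzyloxy-3-methoxybenzyl alcohol
Product: 7 4-benzyloxy-3-methoxybenzyl bromide
Conditions: PBr3, Et2O, 0 °C
Reagents that add atoms: phosphorus tribromide BrP(Br)Br
Why: Bromide displaces the activated phosphite ester in an SN2 reaction (PBr3 bromination of a benzylic alcohol), and the benzyl and methyl ethers are inert at 0 °C.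

Step 4
Reactants: 8 5-bromo-2-hydroxy-3-methoxybenzaldehyde
Product: 9 5-bromo-3-methoxy-2-(methoxymethoxy)benzaldehyde
Conditions: MOMCl, iPr2NEt, CH2Cl2, 0 °C to rt
Reagents that add atoms: chloromethyl methyl ether COCCl
Why: Williamson-type O-alkylation of the phenol with the α-chloro ether (MOM protection) gives a base-stable acetal that the later acid step removes.

Step 5
Reactants: 9 5-bromo-3-methoxy-2-(methoxymethoxy)benzaldehyde
Product: 10 5-bromo-1-methoxy-2-(methoxymethoxy)-3-vinylbenzene
Conditions: Ph3PCH3Br, KOtBu, THF, 0 °C to rt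
Reagents that add atoms: methyltriphenylphosphonium bromide C[P+](c1ccccc1)(c1ccccc1)c1ccccc1.[Br-]
Why: Wittig methylenation with the non-stabilised ylide converts the aldehyde to the styrene, and the aryl bromide and MOM acetal do not react with the ylide.

Step 6
Reactants: 10 5-bromo-1-methoxy-2-(methoxymethoxy)-3-vinylbenzene
Product: 12 2-[5-bromo-3-methoxy-2-(methoxymethoxy)phenyl]ethanol, via B-alkyl-9-BBN adduct 11 (not isolated)
Conditions: 9-BBN (9-borabicyclo[3.3.1]nonane), THF, 0 °C to rt; then NaOH, H2O2, 0 °C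
Reagents that add atoms: hydrogen peroxide OO
Why: The bulky dialkylborane adds anti-Markovnikov to the styrene and alkaline peroxide oxidises the C–B bond to the primary alcohol (Brown hydroboration–oxidation).

Step 7
Reactants: 12 2-[5-bromo-3-methoxy-2-(methoxymethoxy)phenyl]ethanol
Product: 14 [5-bromo-3-methoxy-2-(methoxymethoxy)phenyl]acetic acid, via arylacetaldehyde 13 (not isolated)
Conditions: TEMPO (2,2,6,6-tetramethylpiperidin-1-oxyl, cat.), NaOCl (cat.), NaClO2, MeCN/sodium phosphate buffer pH 6.7, 35 °C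
Reagents that add atoms: sodium chlorite [Na+].[O-]Cl=O
Why: Oxoammonium oxidation to the aldehyde and chlorite oxidation in the same pot (Anelli-type TEMPO oxidation with chlorite as terminal oxidant) is established for electron-rich 2-arylethanols, and the near-neutral pH spares the MOM acetal.

Step 8
Reactants: 14 [5-bromo-3-methoxy-2-(methoxymethoxy)phenyl]acetic acid; 15 (S)-4-benzyl-2-oxazolidinone
Product: 17 (4S)-4-benzyl-3-{[5-bromo-3-methoxy-2-(methoxymethoxy)phenyl]acetyl}oxazolidin-2-one, via pivalic mixed anhydride 16 (not isolated)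
Conditions: PivCl, Et3N, THF, −20 °C; then 15, LiCl, rt
Reagents that add atoms: none
Why: N-Acylation of the Evans auxiliary through the mixed anhydride with LiCl activation is standard, and the hindered pivaloyl carbonyl directs attack to the arylacetyl carbonyl.

Step 9
Reactants: 17 (4S)-4-benzyl-3-{[5-bromo-3-methoxy-2-(methoxymethoxy)phenyl]acetyl}oxazolidin-2-one; 18 4-benzyloxy-3-methoxybenzaldehyde
Product: 21 (4S)-4-benzyl-3-{(2S,3S)-3-(4-benzyloxy-3-methoxyphenyl)-2-[5-bromo-3-methoxy-2-(methoxymethoxy)phenyl]-3-hydroxypropanoyl}oxazolidin-2-one, via dibutylboron Z-enolate 19 (not isolated), via dibutylboron aldolate 20 (not isolated)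
Conditions: Bu2BOTf, iPr2NEt, CH2Cl2, −78 to 0 °C; 18, −78 to 0 °C; then pH 7 buffer, MeOH, H2O2, 0 °C
Reagents that add atoms: none
Why: In this Evans syn-aldol, soft enolisation gives the Z boron enolate, which reacts through a closed Zimmerman–Traxler chair on the face away from the benzyl group of the dipole-minimised auxiliary, so the α-carbon (future benzofuran C3) and the carbinol carbon are set syn as (2S,3S).

Step 10
Reactants: 21 syn-aldol imide
Product: 22 (1S,2R)-1-(4-benzyloxy-3-methoxyphenyl)-2-[5-bromo-3-methoxy-2-(methoxymethoxy)phenyl]propane-1,3-diol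
Conditions: LiBH4, THF/MeOH, 0 °C
Reagents that add atoms: none
Why: Hydride attack at the exocyclic imide carbonyl (reductive cleavage of an N-acyloxazolidinone) releases the primary alcohol and the auxiliary without touching the aryl bromide or either stereocentre.

Step 11
Reactants: 22 (1S,2R)-diol
Product: 24 [(2S,3R)-2-(4-benzyloxy-3-methoxyphenyl)-5-bromo-7-methoxy-2,3-dihydro-1-benzofuran-3-yl]methanol, via free phenol triol 23 (not isolated)
Conditions: HCl (1.25 M in MeOH), 0 °C to rt
Reagents that add atoms: none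
Why: Acid methanolysis frees the phenol and the p-alkoxybenzylic alcohol ionises to a quinone-methide-like cation that the phenol captures in a 5-exo-trig closure (acid-mediated phenylcoumaran ring closure), so C3 is untouched and the reversible closure should place the C2 aryl trans to the C3 hydroxymethyl group.

Step 12
Reactants: 24 dihydrobenzofuran-3-ylmethanol
Product: 25 (2S,3R)-2-(4-benzyloxy-3-methoxyphenyl)-3-(benzyloxymethyl)-5-bromo-7-methoxy-2,3-dihydro-1-benzofuran
Conditions: NaH, BnBr, Bu4NI (cat.), THF, 0 °C to rt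
Reagents that add atoms: benzyl bromide BrCc1ccccc1
Why: Williamson etherification of the primary alkoxide with benzyl bromide under iodide catalysis is selective because no other acidic site is present.

Step 13
Reactants: 25 5-bromo benzyl ether
Product: 27 (2S,3R)-2-(4-benzyloxy-3-methoxyphenyl)-3-(benzyloxymethyl)-7-methoxy-2,3-dihydro-1-benzofuran-5-carbaldehyde, via 5-lithio benzofuran 26 (not isolated)
Conditions: n-BuLi, THF, −78 °C; DMF, −78 to 0 °C; aqueous work-up
Reagents that add atoms: N,N-dimethylformamide CN(C)C=O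
Why: Bromine–lithium exchange at −78 °C outpaces benzylic deprotonation and the aryllithium is formylated by DMF (Bouveault formylation).

Step 14
Reactants: 27 benzofuran-5-carbaldehyde
Product: 28 2-[(2S,3R)-2-(4-benzyloxy-3-methoxyphenyl)-3-(benzyloxymethyl)-7-methoxy-2,3-dihydro-1-benzofuran-5-yl]-1,3-dithiane
Conditions: HS(CH2)3SH, I2 (cat.), CH2Cl2, rt
Reagents that add atoms: propane-1,3-dithiol SCCCS
Why: Iodine-catalysed dithioacetalisation of an aromatic aldehyde runs under near-neutral conditions that should spare the acid-sensitive 2-aryl dihydrobenzofuran and the benzyl ethers.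

Step 15
Reactants: 28 benzofuran-5-yl dithiane; 5 (5R)-5-menthyloxyfuran-2(5H)-one; 7 4-benzyloxy-3-methoxybenzyl bromide
Product: 31 (3R,4R,5R)-3-(4-benzyloxy-3-methoxybenzyl)-4-{2-[(2S,3R)-2-(4-benzyloxy-3-methoxyphenyl)-3-(benzyloxymethyl)-7-methoxy-2,3-dihydro-1-benzofuran-5-yl]-1,3-dithian-2-yl}-5-[(1R,2S,5R)-menthyloxy]dihydrofuran-2(3H)-one, via 2-lithio-1,3-dithiane 29 (not isolated), via lithium lactone enolate 30 (not isolated)
Conditions: n-BuLi, THF, −78 to −20 °C; 5, −78 °C; then 7, TMEDA, −78 °C to rt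
Reagents that add atoms: none
Why: n-BuLi removes the acidic C2–H of the 2-aryl-1,3-dithiane (an acyl-anion equivalent, so the benzylic carbon at C5 of the benzofuran reacts with reversed polarity), the soft sulfur- and aryl-stabilised carbanion adds 1,4 to the butenolide, and the resulting lithium lactone enolate is C-benzylated by the bromide once TMEDA has loosened the aggregate. The closest known reaction type is the tandem conjugate addition–enolate benzylation of lithiated aryl dithianes on 5-menthyloxyfuran-2(5H)-one used for dibenzylbutane and dibenzylbutyrolactone lignans. No ring is closed: the lactone is only a five-membered template whose carbonyl carbon and acetal carbon later become the two hydroxymethyl carbons. C4 is controlled by the acetal centre C5, the nucleophile entering the planar butenolide on the face opposite the menthyloxy group, and C3 is then controlled by C4, the bromide approaching the enolate anti to the very bulky dithianyl substituent, so the all-trans (3R,4R,5R) lactone should result. The step needs 1,4- over 1,2-addition (secured by the delocalised 2-aryl dithiane anion at low temperature), C-monoalkylation (secured by the reactive benzylic bromide and the shielding next to C3) and deprotonation at the dithiane carbon only (secured by its much higher acidity than the benzyl ether and ring C2–H positions).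

Step 16
Reactants: 31 dithianyl lactone
Product: 32 (3R,4R,5R)-3-(4-benzyloxy-3-methoxybenzyl)-4-{[(2S,3R)-2-(4-benzyloxy-3-methoxyphenyl)-3-(benzyloxymethyl)-7-methoxy-2,3-dihydro-1-benzofuran-5-yl]methyl}-5-[(1R,2S,5R)-menthyloxy]dihydrofuran-2(3H)-one
Conditions: NiCl2·6H2O, NaBH4, MeOH/THF, 0 °C to rt
Reagents that add atoms: none
Why: Nickel boride generated in the flask cleaves both C–S bonds (reductive desulfurisation of a dithioacetal to CH2) without hydrogenolysing benzyl ethers and without involving any stereocentre.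

Step 17
Reactants: 32 desulfurised lactone
Product: 33 (2R,3R)-2-(4-benzyloxy-3-methoxybenzyl)-3-{[(2S,3R)-2-(4-benzyloxy-3-methoxyphenyl)-3-(benzyloxymethyl)-7-methoxy-2,3-dihydro-1-benzofuran-5-yl]methyl}butane-1,4-diol
Conditions: LiAlH4, THF, 0 °C to rt
Reagents that add atoms: none
Why: Hydride opens the lactone, the liberated hemiacetal alkoxide expels mentholate and the two aldehyde-level carbons are reduced to CH2OH (LiAlH4 reduction of a γ-alkoxybutyrolactone to a 1,4-diol), leaving the adjacent stereocentres unchanged.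

Step 18
Reactants: 33 tribenzyl diol
Product: 34 CNP0256425.1, (2R,3R)-2-(4-hydroxy-3-methoxybenzyl)-3-{[(2S,3R)-2-(4-hydroxy-3-methoxyphenyl)-3-(hydroxymethyl)-7-methoxy-2,3-dihydro-1-benzofuran-5-yl]methyl}butane-1,4-diol
Conditions: H2 (1 atm), 10% Pd/C, EtOAc/MeOH, rt
Reagents that add atoms: none
Why: Palladium-catalysed hydrogenolysis removes the two aryl benzyl ethers and the alkyl benzyl ether (O-debenzylation), and at 1 atm and room temperature the hindered cyclic C2–O bond of the dihydrobenzofuran should survive if the reaction is stopped at full conversion.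

**Compound list**

1 | furfural | O=Cc1ccco1 | starting material
2 | furfural 2,5-endoperoxide, 2,3,7-trioxabicyclo[2.2.1]hept-5-ene-1-carbaldehyde (not isolated) | O=CC12C=CC(OO1)O2 | intermediate
3 | 5-hydroxyfuran-2(5H)-one (racemic) | O=C1C=CC(O)O1 | intermediate
4 | l-menthol, (1R,2S,5R)-2-isopropyl-5-methylcyclohexanol | CC(C)[C@@H]1CC[C@@H](C)C[C@H]1O | starting material
5 | (5R)-5-[(1R,2S,5R)-menthyloxy]furan-2(5H)-one | O=C1C=C[C@H](O[C@@H]2C[C@H](C)CC[C@H]2C(C)C)O1 | intermediate
6 | 4-benzyloxy-3-methoxybenzyl alcohol | COc1cc(CO)ccc1OCc1ccccc1 | starting material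
7 | 4-benzyloxy-3-methoxybenzyl bromide | COc1cc(CBr)ccc1OCc1ccccc1 | intermediate
8 | 5-bromo-2-hydroxy-3-methoxybenzaldehyde | COc1cc(Br)cc(C=O)c1O | starting material
9 | 5-bromo-3-methoxy-2-(methoxymethoxy)benzaldehyde | COCOc1c(OC)cc(Br)cc1C=O | intermediate
10 | 5-bromo-1-methoxy-2-(methoxymethoxy)-3-vinylbenzene | COCOc1c(OC)cc(Br)cc1C=C | intermediate
11 | 9-{2-[5-bromo-3-methoxy-2-(methoxymethoxy)phenyl]ethyl}-9-borabicyclo[3.3.1]nonane (not isolated) | COCOc1c(OC)cc(Br)cc1CCB1C2CCCC1CCC2 | intermediate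
12 | 2-[5-bromo-3-methoxy-2-(methoxymethoxy)phenyl]ethanol | COCOc1c(OC)cc(Br)cc1CCO | intermediate
13 | [5-bromo-3-methoxy-2-(methoxymethoxy)phenyl]acetaldehyde (not isolated) | COCOc1c(OC)cc(Br)cc1CC=O | intermediate
14 | [5-bromo-3-methoxy-2-(methoxymethoxy)phenyl]acetic acid | COCOc1c(OC)cc(Br)cc1CC(=O)O | intermediate
15 | (S)-4-benzyl-2-oxazolidinone | O=C1N[C@@H](Cc2ccccc2)CO1 | starting material
16 | [5-bromo-3-methoxy-2-(methoxymethoxy)phenyl]acetic pivalic anhydride (not isolated) | COCOc1c(OC)cc(Br)cc1CC(=O)OC(=O)C(C)(C)C | intermediate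
17 | (4S)-4-benzyl-3-{[5-bromo-3-methoxy-2-(methoxymethoxy)phenyl]acetyl}oxazolidin-2-one | COCOc1c(OC)cc(Br)cc1CC(=O)N1[C@@H](Cc2ccccc2)COC1=O | intermediate
18 | 4-benzyloxy-3-methoxybenzaldehyde | COc1cc(C=O)ccc1OCc1ccccc1 | starting material
19 | dibutylboron Z-enolate of 17 (not isolated) | COCOc1c(OC)cc(Br)cc1/C=C(\OB(CCCC)CCCC)N1[C@@H](Cc2ccccc2)COC1=O | intermediate
20 | O-dibutylboryl aldolate of 21 (not isolated) | COCOc1c(OC)cc(Br)cc1[C@H](C(=O)N1[C@@H](Cc2ccccc2)COC1=O)[C@H](OB(CCCC)CCCC)c1ccc(OCc2ccccc2)c(OC)c1 | intermediate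
21 | (4S)-4-benzyl-3-{(2S,3S)-3-(4-benzyloxy-3-methoxyphenyl)-2-[5-bromo-3-methoxy-2-(methoxymethoxy)phenyl]-3-hydroxypropanoyl}oxazolidin-2-one | COCOc1c(OC)cc(Br)cc1[C@H](C(=O)N1[C@@H](Cc2ccccc2)COC1=O)[C@H](O)c1ccc(OCc2ccccc2)c(OC)c1 | intermediate
22 | (1S,2R)-1-(4-benzyloxy-3-methoxyphenyl)-2-[5-bromo-3-methoxy-2-(methoxymethoxy)phenyl]propane-1,3-diol | COCOc1c(OC)cc(Br)cc1[C@H](CO)[C@H](O)c1ccc(OCc2ccccc2)c(OC)c1 | intermediate
23 | (1S,2R)-1-(4-benzyloxy-3-methoxyphenyl)-2-(5-bromo-2-hydroxy-3-methoxyphenyl)propane-1,3-diol (not isolated) | COc1cc(Br)cc([C@H](CO)[C@H](O)c2ccc(OCc3ccccc3)c(OC)c2)c1O | intermediate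
24 | [(2S,3R)-2-(4-benzyloxy-3-methoxyphenyl)-5-bromo-7-methoxy-2,3-dihydro-1-benzofuran-3-yl]methanol | Brc1cc(OC)c2c(c1)[C@H](CO)[C@@H](c1ccc(OCc3ccccc3)c(OC)c1)O2 | intermediate
25 | (2S,3R)-2-(4-benzyloxy-3-methoxyphenyl)-3-(benzyloxymethyl)-5-bromo-7-methoxy-2,3-dihydro-1-benzofuran | Brc1cc(OC)c2c(c1)[C@H](COCc3ccccc3)[C@@H](c1ccc(OCc3ccccc3)c(OC)c1)O2 | intermediate
26 | 5-lithio derivative of 25 (not isolated) | [Li]c1cc(OC)c2c(c1)[C@H](COCc3ccccc3)[C@@H](c1ccc(OCc3ccccc3)c(OC)c1)O2 | intermediate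
27 | (2S,3R)-2-(4-benzyloxy-3-methoxyphenyl)-3-(benzyloxymethyl)-7-methoxy-2,3-dihydro-1-benzofuran-5-carbaldehyde | O=Cc1cc(OC)c2c(c1)[C@H](COCc3ccccc3)[C@@H](c1ccc(OCc3ccccc3)c(OC)c1)O2 | intermediate
28 | 2-[(2S,3R)-2-(4-benzyloxy-3-methoxyphenyl)-3-(benzyloxymethyl)-7-methoxy-2,3-dihydro-1-benzofuran-5-yl]-1,3-dithiane | S1CCCSC1c2cc(OC)c3c(c2)[C@H](COCc4ccccc4)[C@@H](c2ccc(OCc4ccccc4)c(OC)c2)O3 | intermediate
29 | 2-lithio derivative of dithiane 28 (not isolated) | [Li]C1(SCCCS1)c2cc(OC)c3c(c2)[C@H](COCc4ccccc4)[C@@H](c2ccc(OCc4ccccc4)c(OC)c2)O3 | intermediate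
30 | lithium enolate of the (4R,5R)-4-dithianyl-5-menthyloxy lactone (not isolated) | [Li]OC1=C[C@@H](C2(SCCCS2)c3cc(OC)c4c(c3)[C@H](COCc5ccccc5)[C@@H](c3ccc(OCc5ccccc5)c(OC)c3)O4)[C@H](O[C@@H]3C[C@H](C)CC[C@H]3C(C)C)O1 | intermediate
31 | (3R,4R,5R)-3-(4-benzyloxy-3-methoxybenzyl)-4-{2-[(2S,3R)-2-(4-benzyloxy-3-methoxyphenyl)-3-(benzyloxymethyl)-7-methoxy-2,3-dihydro-1-benzofuran-5-yl]-1,3-dithian-2-yl}-5-[(1R,2S,5R)-menthyloxy]dihydrofuran-2(3H)-one | COc1cc(C[C@H]2C(=O)O[C@@H](O[C@@H]3C[C@H](C)CC[C@H]3C(C)C)[C@@H]2C5(SCCCS5)c2cc(OC)c3c(c2)[C@H](COCc4ccccc4)[C@@H](c2ccc(OCc4ccccc4)c(OC)c2)O3)ccc1OCc1ccccc1 | intermediate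
32 | (3R,4R,5R)-3-(4-benzyloxy-3-methoxybenzyl)-4-{[(2S,3R)-2-(4-benzyloxy-3-methoxyphenyl)-3-(benzyloxymethyl)-7-methoxy-2,3-dihydro-1-benzofuran-5-yl]methyl}-5-[(1R,2S,5R)-menthyloxy]dihydrofuran-2(3H)-one | COc1cc(C[C@H]2C(=O)O[C@@H](O[C@@H]3C[C@H](C)CC[C@H]3C(C)C)[C@@H]2Cc2cc(OC)c3c(c2)[C@H](COCc4ccccc4)[C@@H](c2ccc(OCc4ccccc4)c(OC)c2)O3)ccc1OCc1ccccc1 | intermediate
33 | (2R,3R)-2-(4-benzyloxy-3-methoxybenzyl)-3-{[(2S,3R)-2-(4-benzyloxy-3-methoxyphenyl)-3-(benzyloxymethyl)-7-methoxy-2,3-dihydro-1-benzofuran-5-yl]methyl}butane-1,4-diol | COc1cc(C[C@@H](CO)[C@H](CO)Cc2cc(OC)c3c(c2)[C@H](COCc4ccccc4)[C@@H](c2ccc(OCc4ccccc4)c(OC)c2)O3)ccc1OCc1ccccc1 | intermediate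
34 | CNP0256425.1, (2R,3R)-2-(4-hydroxy-3-methoxybenzyl)-3-{[(2S,3R)-2-(4-hydroxy-3-methoxyphenyl)-3-(hydroxymethyl)-7-methoxy-2,3-dihydro-1-benzofuran-5-yl]methyl}butane-1,4-diol | COc1cc(C[C@@H](CO)[C@H](CO)Cc2cc(OC)c3c(c2)[C@H](CO)[C@@H](c2ccc(O)c(OC)c2)O3)ccc1O | target

**Step count and risks**

Total: 18 steps. Longest linear sequence: 15 steps (steps 4 to 18, from 8 to 34).

Steps most likely to fail:

1. Step 15 (tandem addition–alkylation). Lithiation of the heavily functionalised dithiane may be accompanied by metalation elsewhere, and C-alkylation of the crowded enolate may be slow enough that proton quench to the simple Michael adduct wins. The fallback exchanges the polarity of the two benzylic partners while making the same two bonds on the same butenolide; it sets out from 5 (using 18 and 27) and comes back at 33. Aldehyde 18 is condensed with propane-1,3-dithiol (I2 cat.) to 2-(4-benzyloxy-3-methoxyphenyl)-1,3-dithiane F1. Aldehyde 27 is reduced with NaBH4 to the benzofuran-5-ylmethanol F2, which PBr3 converts into the benzofuran-5-ylmethyl bromide F3. Lithiated F1 adds to 5 anti to the menthyloxy group and the enolate is alkylated by F3 anti to the dithianyl group, giving the all-trans regio-exchanged dithianyl lactone F4. Nickel boride then gives the desulfurised lactone F5, and LiAlH4 reduces F5 to diol 33. Because both lactone carbons end as CH2OH, the same (5R)-butenolide delivers the same (2R,3R) diol.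

2. Step 11 (deprotection and ring closure). Ionisation of the benzylic alcohol in the free 1,3-diol may divert into loss of formaldehyde by retro-Prins fragmentation, elimination towards a stilbene, or capture of the liberated formaldehyde equivalent as a cyclic methylene acetal. The fallback closes the ring before the auxiliary is removed, where no free hydroxymethyl group is present; it sets out from 21 and comes back at 24. Treating 21 with HCl in MeOH removes the MOM group and should close the ring to the trans (2S,3S)-dihydrobenzofuran-3-carbonyl oxazolidinone F6. LiBH4 at 0 °C then cleaves the imide reductively to alcohol 24.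

3. Step 18 (global debenzylation). Hydrogenolytic opening of the benzylic C2–O bond of the dihydrobenzofuran may compete, or cleavage of the alkyl benzyl ether may stall. The fallback replaces surface hydrogenolysis by Lewis-acid dealkylation with a cation scavenger; it sets out from 33 and arrives directly at 34. BCl3 with pentamethylbenzene in CH2Cl2 at −78 °C removes all three benzyl groups as benzylpentamethylbenzene; this fallback makes no new compound (F0).

**Further compounds**

F1 | step 15 | 2-(4-benzyloxy-3-methoxyphenyl)-1,3-dithiane | COc1cc(C2SCCCS2)ccc1OCc1ccccc1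
F2 | step 15 | [(2S,3R)-2-(4-benzyloxy-3-methoxyphenyl)-3-(benzyloxymethyl)-7-methoxy-2,3-dihydro-1-benzofuran-5-yl]methanol | OCc1cc(OC)c2c(c1)[C@H](COCc3ccccc3)[C@@H](c1ccc(OCc3ccccc3)c(OC)c1)O2
F3 | step 15 | (2S,3R)-2-(4-benzyloxy-3-methoxyphenyl)-3-(benzyloxymethyl)-5-(bromomethyl)-7-methoxy-2,3-dihydro-1-benzofuran | BrCc1cc(OC)c2c(c1)[C@H](COCc3ccccc3)[C@@H](c1ccc(OCc3ccccc3)c(OC)c1)O2
F4 | step 15 | (3R,4R,5R)-3-{[(2S,3R)-2-(4-benzyloxy-3-methoxyphenyl)-3-(benzyloxymethyl)-7-methoxy-2,3-dihydro-1-benzofuran-5-yl]methyl}-4-[2-(4-benzyloxy-3-methoxyphenyl)-1,3-dithian-2-yl]-5-[(1R,2S,5R)-menthyloxy]dihydrofuran-2(3H)-one | C(c1cc(OC)c2c(c1)[C@H](COCc3ccccc3)[C@@H](c1ccc(OCc3ccccc3)c(OC)c1)O2)[C@H]1C(=O)O[C@@H](O[C@@H]2C[C@H](C)CC[C@H]2C(C)C)[C@@H]1C1(SCCCS1)c1ccc(OCc2ccccc2)c(OC)c1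
F5 | step 15 | (3R,4R,5R)-3-{[(2S,3R)-2-(4-benzyloxy-3-methoxyphenyl)-3-(benzyloxymethyl)-7-methoxy-2,3-dihydro-1-benzofuran-5-yl]methyl}-4-(4-benzyloxy-3-methoxybenzyl)-5-[(1R,2S,5R)-menthyloxy]dihydrofuran-2(3H)-one | C(c1cc(OC)c2c(c1)[C@H](COCc3ccccc3)[C@@H](c1ccc(OCc3ccccc3)c(OC)c1)O2)[C@H]1C(=O)O[C@@H](O[C@@H]2C[C@H](C)CC[C@H]2C(C)C)[C@@H]1Cc1ccc(OCc2ccccc2)c(OC)c1
F6 | step 11 | (4S)-4-benzyl-3-{[(2S,3S)-2-(4-benzyloxy-3-methoxyphenyl)-5-bromo-7-methoxy-2,3-dihydro-1-benzofuran-3-yl]carbonyl}oxazolidin-2-one | Brc1cc(OC)c2c(c1)[C@H](C(=O)N1[C@@H](Cc3ccccc3)COC1=O)[C@@H](c1ccc(OCc3ccccc3)c(OC)c1)O2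
F0 | step 18 | none | none
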